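**Assumption:** the SMILES contains no stereocentre and no stereogenic double bond. The target is achiral, so no stereocontrol is needed and "single enantiomer" does not apply.

## Retrosynthetic overview
1. Target 10 ⇒ benzyl ester 9. The B-ring CO2H is unmasked last by hydrogenolysis.
2. 9 ⇒ depside C(=O)–OAr disconnection into A-ring keto acid 5 and B-ring benzyl olivetolate 7.
3. 5 ⇒ ArCH2–C(=O) disconnection into the lateral dianion of toluic acid 1 and butanoyl Weinreb amide 2.
4. 7 ⇒ olivetolic acid 6 and benzyl bromide.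
5. No ring is formed. Both benzene rings are bought fully oxygenated.

## Route

Step 1
Reactants: 1 2,4-dimethoxy-6-methylbenzoic acid; 2 N-methoxy-N-methylbutanamide
Product: 5 2,4-dimethoxy-6-(2-oxopentyl)benzoic acid, via dilithio dianion 3 (not isolated), via lithium tetrahedral adduct 4 (not isolated)
Conditions: LDA (commercial solution, 2.1 equiv), THF, −78 → −20 °C, 1 h; then 2 (1.1 equiv), −78 → 0 °C; cold 1 M HCl quench (pH 3, 0 °C); NaHCO3 extraction and cold re-acidification
Reagents that add atoms: none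
Why: Carboxylate-directed lateral lithiation gives the benzylic carbanion, which adds only once to the Weinreb amide because chelated adduct 4 collapses to the ketone only on the cold acid quench (Weinreb ketone synthesis); no stereocentre remains in 5.

Step 2
Reactants: 6 olivetolic acid (2,4-dihydroxy-6-pentylbenzoic acid)
Product: 7 benzyl 2,4-dihydroxy-6-pentylbenzoate
Conditions: BnBr (1.05 equiv), KHCO3 (1.2 equiv), DMF, rt → 40 °C
Reagents that add atoms: benzyl bromide, BrCc1ccccc1
Why: KHCO3 ionises only the carboxylic acid and not the phenols, so SN2 carboxylate O-alkylation gives the ester chemoselectively at a temperature too low for decarboxylation.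

Step 3
Reactants: 5 2,4-dimethoxy-6-(2-oxopentyl)benzoic acid; 7 benzyl 2,4-dihydroxy-6-pentylbenzoate
Product: 9 benzyl 4-{[2,4-dimethoxy-6-(2-oxopentyl)benzoyl]oxy}-2-hydroxy-6-pentylbenzoate, via mixed trifluoroacetic anhydride 8 (not isolated)
Conditions: 5 and 7 (1:1) premixed in dry toluene; TFAA (4 equiv) added last, 0 °C → rt, 3 h; aqueous NaHCO3 work-up
Reagents that add atoms: none
Why: In this trifluoroacetic anhydride depside esterification the hindered, electron-rich acid is activated as mixed anhydride 8 (acylium-like) and captured by the free 4-OH of 7, because the 2-OH is hydrogen-bonded to the neighbouring ester carbonyl and stays unreactive.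

Step 4
Reactants: 9 benzyl 4-{[2,4-dimethoxy-6-(2-oxopentyl)benzoyl]oxy}-2-hydroxy-6-pentylbenzoate
Product: 10 4-{[2,4-dimethoxy-6-(2-oxopentyl)benzoyl]oxy}-2-hydroxy-6-pentylbenzoic acid (target)
Conditions: H2 (1 atm), 10% Pd/C, EtOAc, rt
Reagents that add atoms: none
Why: Catalytic hydrogenolysis cleaves only the benzyl ester O–CH2Ph bond, since the aryl ester, aliphatic ketone and methyl ethers are inert at 1 atm and the non-nucleophilic solvent prevents depside transesterification.

## Compound list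
1 | 2,4-dimethoxy-6-methylbenzoic acid | Cc1cc(OC)cc(OC)c1C(=O)O | starting material
2 | N-methoxy-N-methylbutanamide | CCCC(=O)N(C)OC | starting material
3 | lithium 2-(lithiomethyl)-4,6-dimethoxybenzoate (dianion of 1) | [Li]Cc1cc(OC)cc(OC)c1C(=O)O[Li] | intermediate
4 | lithium 2-[2-(lithiooxy)-2-(N-methoxy-N-methylamino)pentyl]-4,6-dimethoxybenzoate (racemic transient centre, lost on quench) | CCCC(O[Li])(Cc1cc(OC)cc(OC)c1C(=O)O[Li])N(C)OC | intermediate
5 | 2,4-dimethoxy-6-(2-oxopentyl)benzoic acid | CCCC(=O)Cc1cc(OC)cc(OC)c1C(=O)O | intermediate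
6 | olivetolic acid (2,4-dihydroxy-6-pentylbenzoic acid) | CCCCCc1cc(O)cc(O)c1C(=O)O | starting material
7 | benzyl 2,4-dihydroxy-6-pentylbenzoate | CCCCCc1cc(O)cc(O)c1C(=O)OCc1ccccc1 | intermediate
8 | 2,4-dimethoxy-6-(2-oxopentyl)benzoic trifluoroacetic anhydride | CCCC(=O)Cc1cc(OC)cc(OC)c1C(=O)OC(=O)C(F)(F)F | intermediate
9 | benzyl 4-{[2,4-dimethoxy-6-(2-oxopentyl)benzoyl]oxy}-2-hydroxy-6-pentylbenzoate | CCCCCc1cc(OC(=O)c2c(CC(=O)CCC)cc(OC)cc2OC)cc(O)c1C(=O)OCc1ccccc1 | intermediate
10 | 4-{[2,4-dimethoxy-6-(2-oxopentyl)benzoyl]oxy}-2-hydroxy-6-pentylbenzoic acid | CCCCCc1cc(OC(=O)c2c(CC(=O)CCC)cc(OC)cc2OC)cc(O)c1C(=O)O | target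

## Step count and risks
Total step count: 4. Longest linear sequence: 3 (1 → 5 → 9 → 10, or 6 → 7 → 9 → 10).

**Risk 1, step 3.** Activated 5 can cyclise through its enol to the isocoumarin enol lactone instead of acylating 7. The fallback sets out from 5 and masks the ketone before any activation.
- Allyl bromide, KHCO3, DMF gives allyl 2,4-dimethoxy-6-(2-oxopentyl)benzoate F1.
- Noyori ketalisation (1,2-bis(trimethylsilyloxy)ethane, cat. TMSOTf, CH2Cl2, −78 → −20 °C) gives allyl 2,4-dimethoxy-6-[(2-propyl-1,3-dioxolan-2-yl)methyl]benzoate F2.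
- Pd(PPh3)4, N-methylaniline, THF, rt frees 2,4-dimethoxy-6-[(2-propyl-1,3-dioxolan-2-yl)methyl]benzoic acid F3.
- Steglich esterification with 7 (DCC, DMAP, CH2Cl2) gives benzyl 4-({2,4-dimethoxy-6-[(2-propyl-1,3-dioxolan-2-yl)methyl]benzoyl}oxy)-2-hydroxy-6-pentylbenzoate F4.
- PPTS in wet acetone removes the ketal, and the fallback comes back to the route at 9.

**Risk 2, step 1.** Dilithiation of the electron-rich acid may be incomplete, or the dianion may simply deprotonate 2. The fallback sets out from 1 and goes through an ester monoanion and a purifiable isocoumarin.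
- MeI, K2CO3, DMF gives methyl 2,4-dimethoxy-6-methylbenzoate F5.
- LDA (1.1 equiv), THF, −78 °C, then 2 gives methyl 2,4-dimethoxy-6-(2-oxopentyl)benzoate F6.
- DBU in refluxing toluene closes it to crystalline 6,8-dimethoxy-3-propylisocoumarin F7.
- KOH in aqueous EtOH at reflux, followed by cold acidification, opens the enol lactone, and the fallback comes back to the route at 5.

**Risk 3, step 4.** Hydrogenolysis may stall, the ketone may be partly reduced, or the salicylic-type acid may be lost during long reaction times. The fallback sets out from 6 and swaps the protecting group so that no H2 is needed.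
- Allyl bromide, KHCO3, DMF gives allyl 2,4-dihydroxy-6-pentylbenzoate F8.
- TFAA coupling with 5 (as in step 3, through 8) gives allyl 4-{[2,4-dimethoxy-6-(2-oxopentyl)benzoyl]oxy}-2-hydroxy-6-pentylbenzoate F9.
- Tsuji–Trost deallylation (Pd(PPh3)4, N-methylaniline, THF, rt) brings the fallback back to the route at 10.

## Further compounds
F1 | step 3 | allyl 2,4-dimethoxy-6-(2-oxopentyl)benzoate | CCCC(=O)Cc1cc(OC)cc(OC)c1C(=O)OCC=C
F2 | step 3 | allyl 2,4-dimethoxy-6-[(2-propyl-1,3-dioxolan-2-yl)methyl]benzoate | CCCC1(Cc2cc(OC)cc(OC)c2C(=O)OCC=C)OCCO1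
F3 | step 3 | 2,4-dimethoxy-6-[(2-propyl-1,3-dioxolan-2-yl)methyl]benzoic acid | CCCC1(Cc2cc(OC)cc(OC)c2C(=O)O)OCCO1
F4 | step 3 | benzyl 4-({2,4-dimethoxy-6-[(2-propyl-1,3-dioxolan-2-yl)methyl]benzoyl}oxy)-2-hydroxy-6-pentylbenzoate | CCCCCc1cc(OC(=O)c2c(CC3(CCC)OCCO3)cc(OC)cc2OC)cc(O)c1C(=O)OCc1ccccc1
F5 | step 1 | methyl 2,4-dimethoxy-6-methylbenzoate | Cc1cc(OC)cc(OC)c1C(=O)OC
F6 | step 1 | methyl 2,4-dimethoxy-6-(2-oxopentyl)benzoate | CCCC(=O)Cc1cc(OC)cc(OC)c1C(=O)OC
F7 | step 1 | 6,8-dimethoxy-3-propylisocoumarin | CCCC1=Cc2cc(OC)cc(OC)c2C(=O)O1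
F8 | step 4 | allyl 2,4-dihydroxy-6-pentylbenzoate | CCCCCc1cc(O)cc(O)c1C(=O)OCC=C
F9 | step 4 | allyl 4-{[2,4-dimethoxy-6-(2-oxopentyl)benzoyl]oxy}-2-hydroxy-6-pentylbenzoate | CCCCCc1cc(OC(=O)c2c(CC(=O)CCC)cc(OC)cc2OC)cc(O)c1C(=O)OCC=C
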